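A direct plan would make the C13 acid A1 from a geranyl halide and a three-carbon acetal Grignard reagent, load it on a chiral oxazolidinone (A2) and alkylate the enolate with a bromoacetate. It would then cleave the auxiliary to the half ester A3, acylate the dianion of A3 with the allylated gentisate A4, and finish by palladium deallylation with decarboxylation.
Its weakest steps would be:
- The run-up to A2: three steps to a simple acid, and the auxiliary is later removed again, so five steps build almost nothing of the final skeleton.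
- The auxiliary alkylation that sets C2: the chirality is stoichiometric, and the centre must then survive alkaline hydroperoxide (a peracid next to two trisubstituted alkenes) and three equivalents of LDA.
- The crossed Claisen acylation of the dianion of A3 with A4: the ester is hindered and electron-rich, C2 can epimerise, and one ester carbon and three allyl groups are discarded at the end.

**Retrosynthetic overview** (butanoic acid numbering: C1 carboxyl, C2 stereocentre, C3 methylene, C4 aryl ketone carbon)
- The target, a 2-substituted 4-aryl-4-oxobutanoic acid, is cut at C1–C2 and at the C2–H bond. C2 is the carbonyl carbon and C3 the methyl group of commercial (E)-geranylacetone, which also brings the whole dienyl chain. C1 is carbon monoxide. C4 and the 2,5-dioxygenated benzene ring come from methyl gentisate.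
- Order: Claisen acylation to a 1,3-diketone, Z-selective enol triflate at the C2 oxygen, hydroxycarbonylation to a (Z)-2-alkyl-3-aroylacrylic acid, then enantioselective hydrogenation of C2=C3. No ring is formed; the benzene ring is bought.
- The design needs no chain homologation, no auxiliary, no discarded carbon and no strong base once the stereocentre exists. The only protecting groups are two MOM ethers, removed last.

Key step: step 5

Assumption: the ligand enantiomer in step 5 is chosen to deliver hydrogen to the face of C2=C3 that gives (S)-10.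

Step 1
Reactants: 1 methyl 2,5-dihydroxybenzoate (methyl gentisate); 2 chloromethyl methyl ether
Product: 3 methyl 2,5-bis(methoxymethoxy)benzoate
Conditions: NaH (2.4 equiv), THF/DMF, 0 °C; then 2 (2.6 equiv), 0 °C → rt
Reagents that add atoms: chloromethyl methyl ether (2), COCCl
Why: Williamson-type O-alkylation of both phenoxides (NaH is needed for the hydrogen-bonded 2-OH) gives a non-enolisable aryl ester whose acetal groups tolerate base, palladium and hydrogenation.

Step 2
Reactants: 4 (E)-geranylacetone, (5E)-6,10-dimethylundeca-5,9-dien-2-one; 3 methyl 2,5-bis(methoxymethoxy)benzoate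
Product: 6 (6E)-1-[2,5-bis(methoxymethoxy)phenyl]-7,11-dimethyldodeca-6,10-diene-1,3-dione, via lithium enolate 5 (not isolated)
Conditions: LDA (2.2 equiv), 4 (2.2 equiv), THF, −78 °C; then 3 (1.0 equiv), −78 °C → rt; aq. NH4Cl
Reagents that add atoms: methyl 2,5-bis(methoxymethoxy)benzoate (3), COC(=O)c1cc(OCOC)ccc1OCOC; LDA, CC(C)[N-]C(C)C.[Li+] (Li held only in 5)
Why: Crossed Claisen condensation, in which the kinetic methyl enolate of 4 attacks the non-enolisable ester and the diketone is trapped as its enolate by the second equivalent of 5, which makes the acylation irreversible; no stereocentre is formed.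

Step 3
Reactants: 6 (6E)-1-[2,5-bis(methoxymethoxy)phenyl]-7,11-dimethyldodeca-6,10-diene-1,3-dione
Product: 8 (2Z,6E)-1-[2,5-bis(methoxymethoxy)phenyl]-7,11-dimethyl-1-oxododeca-2,6,10-trien-3-yl trifluoromethanesulfonate, via sodium diketonate 7 (not isolated)
Conditions: NaH (1.1 equiv), THF, 0 °C; then PhNTf2 (1.15 equiv), 0 °C → rt; aq. NH4Cl
Reagents that add atoms: N-phenylbis(trifluoromethanesulfonimide), O=S(=O)(N(c1ccccc1)S(=O)(=O)C(F)(F)F)C(F)(F)F; sodium hydride, [Na+].[H-] (Na held only in 7)
Why: O-sulfonylation of the chelated sodium diketonate, where the cation holds both oxygens cis (Z enol triflate) and the bulky triflimide should attack the alkyl-side oxygen, remote from the ortho-substituted aryl ring, so that the aryl ketone stays in place.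

Step 4
Reactants: 8 (2Z,6E)-1-[2,5-bis(methoxymethoxy)phenyl]-7,11-dimethyl-1-oxododeca-2,6,10-trien-3-yl trifluoromethanesulfonate
Product: 9 (2Z,5E)-2-{2-[2,5-bis(methoxymethoxy)phenyl]-2-oxoethylidene}-6,10-dimethylundeca-5,9-dienoic acid
Conditions: Pd(OAc)2 (5 mol %), dppp (6 mol %), CO (1 atm), H2O (10 equiv), i-Pr2NEt (3 equiv), DMF, 25 → 45 °C; cold 1 M HCl to pH 3
Reagents that add atoms: carbon monoxide, [C-]#[O+]; water, O
Why: Palladium-catalysed hydroxycarbonylation of an enol triflate, in which zerovalent palladium inserts into the activated C–O bond with retention, CO inserts and water cleaves the acylpalladium, so C1 is introduced with the Z geometry intact.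

Step 5
Reactants: 9 (2Z,5E)-2-{2-[2,5-bis(methoxymethoxy)phenyl]-2-oxoethylidene}-6,10-dimethylundeca-5,9-dienoic acid
Product: 10 (2S,5E)-2-{2-[2,5-bis(methoxymethoxy)phenyl]-2-oxoethyl}-6,10-dimethylundeca-5,9-dienoic acid
Conditions: Ru(OAc)2(H8-BINAP) (1 mol %, enantiomer chosen for the 2S configuration of 10), Et3N (0.5 equiv), H2 (5 bar), degassed MeOH, 25 °C
Reagents that add atoms: none
Why: Carboxylate-directed asymmetric hydrogenation: 9 replaces an acetate on divalent ruthenium, H2 is cleaved heterolytically, and migratory insertion delivers the hydride to C2 while ruthenium binds C3 in a five-membered carboxylate chelate that is then protonated. The closest known reaction type is the hydrogenation of 2-alkyl-substituted α,β-unsaturated carboxylic acids with BINAP-type ruthenium dicarboxylates. No ring is closed. The C2 stereocentre is set by the axially chiral diphosphine, whose P-aryl groups leave one face of the chelated alkene open, and the single Z geometry from steps 3 and 4 ties that face to one enantiomer. The step must reduce one of three trisubstituted C=C bonds and leave the aryl ketone alone; only C2=C3 can chelate through the carboxylate and is polarised by the C4 ketone towards hydride attack at C2, whereas isolated trisubstituted alkenes and aryl ketones are not reduced by this catalyst type.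

Step 6
Reactants: 10 (2S,5E)-2-{2-[2,5-bis(methoxymethoxy)phenyl]-2-oxoethyl}-6,10-dimethylundeca-5,9-dienoic acid
Product: 11 (2S,5E)-2-[2-(2,5-dihydroxyphenyl)-2-oxoethyl]-6,10-dimethylundeca-5,9-dienoic acid
Conditions: 2 M HCl, THF/i-PrOH/H2O, 35 °C, N2
Reagents that add atoms: none
Why: Acid-catalysed hydrolysis of the two aryl methoxymethyl acetals should be much faster in dilute acid than protonation of the trisubstituted alkenes; isopropanol replaces methanol to avoid esterification, and C2, which is α only to a carboxylic acid, does not enolise.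

**Compound list**
1 | methyl 2,5-dihydroxybenzoate | COC(=O)c1cc(O)ccc1O | starting material
2 | chloromethyl methyl ether | COCCl | starting material
3 | methyl 2,5-bis(methoxymethoxy)benzoate | COC(=O)c1cc(OCOC)ccc1OCOC | intermediate
4 | (E)-geranylacetone, (5E)-6,10-dimethylundeca-5,9-dien-2-one | CC(C)=CCC/C(C)=C/CCC(C)=O | starting material
5 | lithium (5E)-6,10-dimethylundeca-1,5,9-trien-2-olate | CC(C)=CCC/C(C)=C/CCC(=C)[O-].[Li+] | intermediate
6 | (6E)-1-[2,5-bis(methoxymethoxy)phenyl]-7,11-dimethyldodeca-6,10-diene-1,3-dione | CC(C)=CCC/C(C)=C/CCC(=O)CC(=O)c1cc(OCOC)ccc1OCOC | intermediate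
7 | sodium (2Z,6E)-1-[2,5-bis(methoxymethoxy)phenyl]-7,11-dimethyl-1-oxododeca-2,6,10-trien-3-olate | CC(C)=CCC/C(C)=C/CC/C([O-])=C/C(=O)c1cc(OCOC)ccc1OCOC.[Na+] | intermediate
8 | (2Z,6E)-1-[2,5-bis(methoxymethoxy)phenyl]-7,11-dimethyl-1-oxododeca-2,6,10-trien-3-yl trifluoromethanesulfonate | CC(C)=CCC/C(C)=C/CC/C(OS(=O)(=O)C(F)(F)F)=C/C(=O)c1cc(OCOC)ccc1OCOC | intermediate
9 | (2Z,5E)-2-{2-[2,5-bis(methoxymethoxy)phenyl]-2-oxoethylidene}-6,10-dimethylundeca-5,9-dienoic acid | CC(C)=CCC/C(C)=C/CC/C(C(=O)O)=C/C(=O)c1cc(OCOC)ccc1OCOC | intermediate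
10 | (2S,5E)-2-{2-[2,5-bis(methoxymethoxy)phenyl]-2-oxoethyl}-6,10-dimethylundeca-5,9-dienoic acid | CC(C)=CCC/C(C)=C/CC[C@@H](CC(=O)c1cc(OCOC)ccc1OCOC)C(=O)O | intermediate
11 | (2S,5E)-2-[2-(2,5-dihydroxyphenyl)-2-oxoethyl]-6,10-dimethylundeca-5,9-dienoic acid | CC(C)=CCC/C(C)=C/CC[C@@H](CC(=O)c1cc(O)ccc1O)C(=O)O | target

Total step count: 6. Longest linear sequence: 6 steps (1 → 3 → 6 → 8 → 9 → 10 → 11); 4 enters at step 2.

**Steps most likely to fail**

1. Step 5 (key step). Face selectivity on the hindered Z-trisubstituted acid may be too low, or the amine may move the C2=C3 double bond out of conjugation before it is reduced; either would erode enantiomeric purity. The fallback sets the centre by enantioselective protonation instead; it sets out from 4 and comes back at 10. The kinetic enolate 5 of 4 would be trapped with PhNTf2 as (5E)-6,10-dimethylundeca-1,5,9-trien-2-yl trifluoromethanesulfonate F1. Methoxycarbonylation (Pd(OAc)2, dppp, CO, MeOH, Et3N, DMF) would give methyl (5E)-6,10-dimethyl-2-methylideneundeca-5,9-dienoate F2. A carbene-catalysed intermolecular Stetter reaction (chiral bicyclic triazolium salt, K2CO3, toluene) of F2 with 2,5-bis(methoxymethoxy)benzaldehyde F3, prepared like 3 from the commercial dihydroxy aldehyde, would form the C3–C4 bond and protonate the ester enolate enantioselectively. This would give methyl (2S,5E)-2-{2-[2,5-bis(methoxymethoxy)phenyl]-2-oxoethyl}-6,10-dimethylundeca-5,9-dienoate F4, and LiOH in THF/H2O at 0 °C would hydrolyse F4 to 10.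

2. Step 3. Sulfonylation may occur partly at the aryl-side oxygen, which would later place the carboxyl group on C4 instead of C2. The fallback fixes the regiochemistry through an ynone; it sets out from 4 and 3 and comes back at 9. One-pot treatment of 4 (LDA; ClP(O)(OEt)2; then LDA, 2.2 equiv) would pass through diethyl (5E)-6,10-dimethylundeca-1,5,9-trien-2-yl phosphate F5 to the alkyne (5E)-6,10-dimethylundeca-5,9-dien-1-yne F6. Ester 3 would be converted with MeNHOMe·HCl and i-PrMgCl into N-methoxy-N-methyl-2,5-bis(methoxymethoxy)benzamide F7. The lithium acetylide of F6 (n-BuLi, THF, −78 °C) and F7 would give (6E)-1-[2,5-bis(methoxymethoxy)phenyl]-7,11-dimethyldodeca-6,10-dien-2-yn-1-one F8. Anti-hydroiodination (NaI, AcOH, rt) places iodine only at C3 and would give (2Z,6E)-1-[2,5-bis(methoxymethoxy)phenyl]-3-iodo-7,11-dimethyldodeca-2,6,10-trien-1-one F9. F9 would take the place of 8 under the conditions of step 4 and give 9.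

3. Step 4. Water and amine may solvolyse the vinylogous acyl triflate back to the diketone faster than zerovalent palladium inserts. The fallback brings in C1 at the aldehyde level without an oxygen nucleophile; it sets out from 8 and comes back at 9. Reductive carbonylation (Pd(OAc)2, dppp, CO, Et3SiH, Et3N, DMF) would give (2Z,5E)-2-{2-[2,5-bis(methoxymethoxy)phenyl]-2-oxoethylidene}-6,10-dimethylundeca-5,9-dienal F10. A Pinnick oxidation (NaClO2, NaH2PO4, 2-methyl-2-butene, t-BuOH/H2O) would convert F10 into 9.

**Further compounds**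
F1 | step 5 | (5E)-6,10-dimethylundeca-1,5,9-trien-2-yl trifluoromethanesulfonate | CC(C)=CCC/C(C)=C/CCC(=C)OS(=O)(=O)C(F)(F)F
F2 | step 5 | methyl (5E)-6,10-dimethyl-2-methylideneundeca-5,9-dienoate | CC(C)=CCC/C(C)=C/CCC(=C)C(=O)OC
F3 | step 5 | 2,5-bis(methoxymethoxy)benzaldehyde | COCOc1ccc(OCOC)c(C=O)c1
F4 | step 5 | methyl (2S,5E)-2-{2-[2,5-bis(methoxymethoxy)phenyl]-2-oxoethyl}-6,10-dimethylundeca-5,9-dienoate | CC(C)=CCC/C(C)=C/CC[C@@H](CC(=O)c1cc(OCOC)ccc1OCOC)C(=O)OC
F5 | step 3 | diethyl (5E)-6,10-dimethylundeca-1,5,9-trien-2-yl phosphate | CC(C)=CCC/C(C)=C/CCC(=C)OP(=O)(OCC)OCC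
F6 | step 3 | (5E)-6,10-dimethylundeca-5,9-dien-1-yne | CC(C)=CCC/C(C)=C/CCC#C
F7 | step 3 | N-methoxy-N-methyl-2,5-bis(methoxymethoxy)benzamide | CON(C)C(=O)c1cc(OCOC)ccc1OCOC
F8 | step 3 | (6E)-1-[2,5-bis(methoxymethoxy)phenyl]-7,11-dimethyldodeca-6,10-dien-2-yn-1-one | CC(C)=CCC/C(C)=C/CCC#CC(=O)c1cc(OCOC)ccc1OCOC
F9 | step 3 | (2Z,6E)-1-[2,5-bis(methoxymethoxy)phenyl]-3-iodo-7,11-dimethyldodeca-2,6,10-trien-1-one | CC(C)=CCC/C(C)=C/CC/C(I)=C/C(=O)c1cc(OCOC)ccc1OCOC
F10 | step 4 | (2Z,5E)-2-{2-[2,5-bis(methoxymethoxy)phenyl]-2-oxoethylidene}-6,10-dimethylundeca-5,9-dienal | CC(C)=CCC/C(C)=C/CC/C(C=O)=C/C(=O)c1cc(OCOC)ccc1OCOC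
A1 | direct plan | (5E)-6,10-dimethylundeca-5,9-dienoic acid | CC(C)=CCC/C(C)=C/CCCC(=O)O
A2 | direct plan | (4R)-4-benzyl-3-[(5E)-6,10-dimethylundeca-5,9-dienoyl]-1,3-oxazolidin-2-one | CC(C)=CCC/C(C)=C/CCCC(=O)N1[C@H](Cc2ccccc2)COC1=O
A3 | direct plan | (2S,5E)-2-[2-(allyloxy)-2-oxoethyl]-6,10-dimethylundeca-5,9-dienoic acid | CC(C)=CCC/C(C)=C/CC[C@@H](CC(=O)OCC=C)C(=O)O
A4 | direct plan | allyl 2,5-bis(allyloxy)benzoate | C=CCOC(=O)c1cc(OCC=C)ccc1OCC=C
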